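All runs were generated by integration with made-up constants.

Slowness shows in molar amounts: at 20.0 h the Vy.Ry and Wu together read between 0.0165 M and 0.0181 M in the three earlier runs, despite their different charges.

| flask | Jo | Ry | remark | time |
|---|---|---|---|---|
| violet | 0.13 M | 0.14 M | run made earlier |  |
| amber | 0.30 M | 0.14 M | run made earlier |  |
| ochre | 0.20 M | 0.070 M | run made earlier |  |
| flask | 0.20 M | 0.140 M |  | 30 h |

| run | time / h | Vy.Ry / % | Wu / % |
|---|---|---|---|
| violet | 1.33 | 1.7 | 0 |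
| violet | 2.50 | 0 | 0 |
| violet | 5.00 | 1.2 | 0 |
| violet | 10.0 | 5.4 | 0.1 |
| violet | 20.0 | 11.6 | 2.3 |
| amber | 4.00 | 1.3 | 1.3 |
| amber | 8.00 | 0.9 | 0.6 |
| amber | 10.0 | 1.7 | 0 |
| amber | 15.0 | 4.6 | 0.3 |
| amber | 20.0 | 5.1 | 0.4 |
| ochre | 4.00 | 0.3 | 0 |
| ochre | 8.00 | 0.5 | 0 |
| ochre | 10.0 | 3.0 | 0.9 |
| ochre | 15.0 | 3.7 | 0 |
| ochre | 20.0 | 6.7 | 1.7 |

(each reading ± 1 percentage point)

- the Vy.Ry and Wu together standing at 30 h, as a percentage of the Jo charged
- concentration of Vy in solution at 30 h, in percent of saturation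

- percentages count the Jo that a species holds: one Vy.Vy.Ry or Jo.Vy.Ry counts as two
- Vy.Ry is meant together with its Wu
- solid, in amounts per volume of the solution: Jo, Wu
- the earlier runs were read with a standard deviation of 1 percentage point
- on the list of suspects stand: Jo <-> Vy; Vy + Ry -> Vy.Ry; Vy + Vy.Ry -> Vy.Vy.Ry; Wu <-> Vy.Ry; Jo + Vy.Ry -> Jo.Vy.Ry
- at the start none of Jo is in solution
- Vy means what is dissolved; the solid is not counted in it

I average those readings to 0.0171 M, and the readings at 10.0 h to 0.00668 M. The climb, the molar gain of Vy.Ry and Wu per hour between those two times, an apparent zero-order rate, reads 0.00104 M h⁻¹.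

For the new flask the charges allow 70.0% of the Jo charged, which is loose. I tighten this by estimate, not by proof, and from scattered readings: holding the climb on to 30 h gives my ceiling, 13.8%, and no gain after 20.0 h gives my floor, 8.56%. The forecast puts the product at 14%, beside my ceiling, in the words “That points to slow dissolution of Jo as the limit”, and it puts Vy at 15% of saturation.

The flask gives 11.3%, inside the bracket, with Vy at 30.7% of saturation.

    Jo ⇌ Vy, rate k1*(cs1 - [Vy]) while solid is left; crystals form when [Vy] > cs1 (solubility = 0.140 M, k = 8.10 × 10⁻⁶ s⁻¹)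
    Vy + Ry → Vy.Ry (k = 1.20 × 10⁻⁴ M⁻¹ s⁻¹)
    Vy + Vy.Ry → Vy.Vy.Ry (k = 1.90 × 10⁻⁴ M⁻¹ s⁻¹)
    Wu ⇌ Vy.Ry, rate k4*(cs4 - [Vy.Ry]) while solid is left; crystals form when [Vy.Ry] > cs4 (solubility = 0.0730 M, k = 3.90 × 10⁻⁴ s⁻¹)
    Jo + Vy.Ry → Jo.Vy.Ry (k = 8.60 × 10⁻⁵ M⁻¹ s⁻¹)

Taken from the average reading of 0.0171 M in the earlier runs, the stand of 0.0227 M in this flask implies an average gain after 20.0 h of 5.56 × 10⁻⁴ M h⁻¹, half the climb. Part of what holds the stand down is the slow dissolving of Jo acting together with the conversion of Jo + Vy.Ry into Jo.Vy.Ry: this flask gives 18.2% with fast dissolving and 16.3% without the conversion, against 11.3%. Read at 12 h, the same flask is nearer the climb: from 0.00668 M the climb gives 4.39%, and the flask stands at 4.61%.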